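**Plan** (target numbered as a bicyclo[3.2.1]octan-8-one: C1 = OMe bridgehead, C2 = CHOH, C3 = CHOMe, C5 = allyl bridgehead, C6 = CHMe, C7 = CHAr, C8 = C=O)
- Cuts: C1–C2 (intramolecular aldol), C7–aryl (conjugate addition), C5–allyl (enolate alkylation), then C8–C1 together with C6–C7 in one operation (acylation of 1-methoxyvinyllithium followed by Nazarov closure).
- Enabling feature: the five-membered ring C5–C8(=O)–C1(OMe)–C7–C6 is a cyclopentanone whose carbonyl carbon carries an O-substituted α-carbon, i.e. a masked 2-methoxycyclopent-2-enone, the retron of an alkoxy-polarized Nazarov cyclization. C8, C5, C4, C3, C2 and the C3 oxygen are the skeleton of (R)-5-(hydroxymethyl)butyrolactone.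
- Forward order: lactone → α-ethylidene lactone → five-membered ring → quaternary C5 → aryl at C7 → six-membered ring (C1–C2) last.
- Stereochemistry: C3 from the chiral pool; C6 from catalyst-controlled conrotation; C5 and C7 by attack anti to the C6 methyl group; C1 by the tether; C2 by a chelated chair aldolate.

Key step: step 3

Assumption: ring carbons α to the ketone that still carry hydrogen are epimerizable and are re-enolized later, so they are drawn without configuration in the intermediates concerned.

Step 1
Reactants: 1 (5R)-5-(hydroxymethyl)oxolan-2-one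
Product: 2 (5R)-5-{[tert-butyl(diphenyl)silyl]oxymethyl}oxolan-2-one
Conditions: t-BuPh2SiCl, imidazole, CH2Cl2, 0 °C → rt
Reagents that add atoms: tert-butyl(chloro)diphenylsilane CC(C)(C)[Si](Cl)(c1ccccc1)c1ccccc1
Why: O-silylation of the primary alcohol gives a silyl ether that should survive amide bases, organolithium, acid and cuprate and fall to fluoride later; the stereocentre is not touched.

Step 2
Reactants: 2 (5R)-5-{[tert-butyl(diphenyl)silyl]oxymethyl}oxolan-2-one; 3 acetaldehyde
Product: 6 (3E,5R)-5-{[tert-butyl(diphenyl)silyl]oxymethyl}-3-ethylideneoxolan-2-one, via aldol adduct 4 (not isolated), via mesylate 5 (not isolated)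
Conditions: LiN(iPr)2, THF, −78 °C; CH3CHO; MeSO2Cl, −78 → 0 °C; then DBU, rt
Reagents that add atoms: none
Why: Aldol addition of the lactone lithium enolate, mesylation of the aldolate and E1cB elimination (aldol condensation) should give the conjugated alkylidene lactone as the more stable (E) isomer (methyl trans to C=O), with C5 unaffected.

Step 3
Reactants: 6 (3E,5R)-5-{[tert-butyl(diphenyl)silyl]oxymethyl}-3-ethylideneoxolan-2-one; 7 methyl vinyl ether
Product: 10 (4S)-5-[(2R)-3-{[tert-butyl(diphenyl)silyl]oxy}-2-hydroxypropyl]-2-methoxy-4-methylcyclopent-2-en-1-one, via lactol 8 (not isolated), via hydroxy dienone 9 (not isolated)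
Conditions: 7 (excess), t-BuLi, THF, −78 → 0 °C; 6, −78 °C; TfOH (1.0 equiv), −78 °C; THF exchanged for CHCl3; chiral 3,3′-di(9-phenanthryl)-H8-BINOL N-triflylphosphoramide (5 mol%, enantiomer matched to 4S), 0 °C; aq. NaHCO3
Reagents that add atoms: none
Why: Proposed new method: 1-methoxyvinyllithium adds 1,2 to the lactone carbonyl (bond C1–C2 of the future cyclopentenone) and the adduct is stored as a lithium lactolate, which TfOH releases as lactol 8 in equilibrium with the cross-conjugated 2-methoxy dienone 9; the chiral acid then protonates 9 and the hydroxypentadienyl cation undergoes thermal 4π conrotatory electrocyclization (Nazarov cyclization) to form C3–C4, the methoxy group localizing the charge at C2 so that proton loss from C3 gives the 2-methoxy enone. The closest known reaction types are the one-flask cyclopentannelation in which an α-lithio enol ether is acylated by an α,β-unsaturated amide and the α-alkoxy dienone cyclizes on acidification, and the chiral Brønsted acid catalysed Nazarov cyclization of isolated 2-alkoxy-1,4-dien-3-ones; new here is their telescoping, from a lactone, under catalyst control. The only ring closed is the cyclopentenone, by electrocyclization of a pentadienyl cation and not by a polar 5-endo attack. The new stereocentre C4 is fixed by the sense of conrotation, which the chiral counter-anion held at the chelating C=O/OMe site should dictate, whereas C5 is epimerizable and left undefined. The step needs 1,2- rather than 1,4-addition and a single addition (hard organolithium at −78 °C, β-methyl group, lactolate inert until protonated), the (E)-ethylidene geometry that places the methyl group outside the U-shaped cation, and no achiral acid at the cyclization stage (one equivalent of TfOH only, LiOTf being non-basic). Since the (R)-carbinol centre of the lactone is retained, any C4 epimer is a diastereomer and can be removed by chromatography.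

Step 4
Reactants: 10 (4S)-5-[(2R)-3-{[tert-butyl(diphenyl)silyl]oxy}-2-hydroxypropyl]-2-methoxy-4-methylcyclopent-2-en-1-one
Product: 11 (4S)-5-[(2R)-3-{[tert-butyl(diphenyl)silyl]oxy}-2-methoxypropyl]-2-methoxy-4-methylcyclopent-2-en-1-one
Conditions: MeOTf, 2,6-di-tert-butyl-4-methylpyridine, CH2Cl2, 0 °C → rt
Reagents that add atoms: methyl trifluoromethanesulfonate COS(=O)(=O)C(F)(F)F
Why: O-methylation of the secondary alcohol with a strong methylating agent and a hindered non-nucleophilic base avoids alkoxide formation, and with it silyl migration and enolization of the enone; no stereocentre is changed.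

Step 5
Reactants: 11 (4S)-5-[(2R)-3-{[tert-butyl(diphenyl)silyl]oxy}-2-methoxypropyl]-2-methoxy-4-methylcyclopent-2-en-1-one; 12 allyl bromide
Product: 13 (4S,5S)-5-[(2R)-3-{[tert-butyl(diphenyl)silyl]oxy}-2-methoxypropyl]-2-methoxy-4-methyl-5-(prop-2-en-1-yl)cyclopent-2-en-1-one
Conditions: LiN(iPr)2, THF, −78 °C; 12, DMPU, −78 → −20 °C
Reagents that add atoms: none
Why: Kinetic α′-deprotonation of the cyclopentenone gives the cross-conjugated lithium enolate, and enolate alkylation should occur on the face anti to the adjacent C4 methyl group, so the quaternary C5 carries allyl trans and the oxygenated side chain cis to methyl.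

Step 6
Reactants: 13 (4S,5S)-5-[(2R)-3-{[tert-butyl(diphenyl)silyl]oxy}-2-methoxypropyl]-2-methoxy-4-methyl-5-(prop-2-en-1-yl)cyclopent-2-en-1-one; 14 (3,4,5-trimethoxyphenyl)magnesium bromide
Product: 16 (2S,3S,4R)-2-[(2R)-3-hydroxy-2-methoxypropyl]-5-methoxy-3-methyl-2-(prop-2-en-1-yl)-4-(3,4,5-trimethoxyphenyl)cyclopentan-1-one, via silyl enol ether 15 (not isolated)
Conditions: 14, CuBr·SMe2 (20 mol%), Me3SiCl, THF, −78 → −30 °C; then Bu4NF, THF, 0 °C → rt
Reagents that add atoms: none
Why: Copper-catalysed conjugate addition of the aryl Grignard reagent with silyl trapping should deliver the aryl group to the enone β-carbon anti to the vicinal methyl group (aryl trans to methyl), and fluoride then cleaves both the enol silane and the silyl ether; the methoxy-bearing α-carbon is left as an epimer mixture.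

Step 7
Reactants: 16 (2S,3S,4R)-2-[(2R)-3-hydroxy-2-methoxypropyl]-5-methoxy-3-methyl-2-(prop-2-en-1-yl)-4-(3,4,5-trimethoxyphenyl)cyclopentan-1-one
Product: 17 (2R)-2-methoxy-3-[(1S,4R,5S)-3-methoxy-5-methyl-2-oxo-1-(prop-2-en-1-yl)-4-(3,4,5-trimethoxyphenyl)cyclopentyl]propanal
Conditions: Dess–Martin periodinane, NaHCO3, CH2Cl2, 0 °C → rt
Reagents that add atoms: none
Why: Dess–Martin oxidation converts the primary alcohol to the α-methoxy aldehyde under buffered, near-neutral conditions that should leave the ketone, the alkene and the α-stereocentre alone.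

Step 8
Reactants: 17 (2R)-2-methoxy-3-[(1S,4R,5S)-3-methoxy-5-methyl-2-oxo-1-(prop-2-en-1-yl)-4-(3,4,5-trimethoxyphenyl)cyclopentyl]propanal
Product: 18 (1R,2R,3R,5S,6S,7R)-2-hydroxy-1,3-dimethoxy-6-methyl-5-(prop-2-en-1-yl)-7-(3,4,5-trimethoxyphenyl)bicyclo[3.2.1]octan-8-one
Conditions: MgBr2·OEt2, Et3N, CH2Cl2, 0 °C → rt
Reagents that add atoms: none
Why: Soft enolization of the α-methoxy ketone at its only α-hydrogen and intramolecular aldol addition (6-(enolendo)-exo-trig) closes the six-membered ring; C1 is dictated by the tether (side chain cis to the C6 methyl), the C2 hydroxyl is axial and syn to C8=O because the magnesium aldolate is chelated by that carbonyl in a closed chair transition state, and the C3 methoxy group stays equatorial, which is also where any epimerization of the aldehyde α-carbon would lead.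

**Compound list**
1 | (5R)-5-(hydroxymethyl)oxolan-2-one | O=C1CC[C@H](CO)O1 | starting material
2 | (5R)-5-{[tert-butyl(diphenyl)silyl]oxymethyl}oxolan-2-one | O=C1CC[C@H](CO[Si](c2ccccc2)(c2ccccc2)C(C)(C)C)O1 | intermediate
3 | acetaldehyde | CC=O | starting material
4 | (5R)-5-{[tert-butyl(diphenyl)silyl]oxymethyl}-3-(1-hydroxyethyl)oxolan-2-one (lithium alkoxide in the flask, diastereomer mixture) | CC(O)C1C[C@H](CO[Si](c2ccccc2)(c2ccccc2)C(C)(C)C)OC1=O | intermediate
5 | 1-[(5R)-5-{[tert-butyl(diphenyl)silyl]oxymethyl}-2-oxooxolan-3-yl]ethyl methanesulfonate (diastereomer mixture) | CC(OS(C)(=O)=O)C1C[C@H](CO[Si](c2ccccc2)(c2ccccc2)C(C)(C)C)OC1=O | intermediate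
6 | (3E,5R)-5-{[tert-butyl(diphenyl)silyl]oxymethyl}-3-ethylideneoxolan-2-one | C/C=C1\C[C@H](CO[Si](c2ccccc2)(c2ccccc2)C(C)(C)C)OC1=O | intermediate
7 | methyl vinyl ether (methoxyethene) | C=COC | starting material
8 | (3E,5R)-5-{[tert-butyl(diphenyl)silyl]oxymethyl}-3-ethylidene-2-(1-methoxyethenyl)oxolan-2-ol (anomer mixture) | C/C=C1\C[C@H](CO[Si](c2ccccc2)(c2ccccc2)C(C)(C)C)OC1(O)C(=C)OC | intermediate
9 | (4E)-4-[(2R)-3-{[tert-butyl(diphenyl)silyl]oxy}-2-hydroxypropyl]-2-methoxyhexa-1,4-dien-3-one | C/C=C(/C(=O)C(=C)OC)C[C@@H](O)CO[Si](c1ccccc1)(c1ccccc1)C(C)(C)C | intermediate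
10 | (4S)-5-[(2R)-3-{[tert-butyl(diphenyl)silyl]oxy}-2-hydroxypropyl]-2-methoxy-4-methylcyclopent-2-en-1-one (C5 epimers) | O=C1C(OC)=C[C@H](C)C1C[C@@H](O)CO[Si](c2ccccc2)(c2ccccc2)C(C)(C)C | intermediate
11 | (4S)-5-[(2R)-3-{[tert-butyl(diphenyl)silyl]oxy}-2-methoxypropyl]-2-methoxy-4-methylcyclopent-2-en-1-one (C5 epimers) | O=C1C(OC)=C[C@H](C)C1C[C@@H](OC)CO[Si](c2ccccc2)(c2ccccc2)C(C)(C)C | intermediate
12 | allyl bromide (3-bromoprop-1-ene) | C=CCBr | starting material
13 | (4S,5S)-5-[(2R)-3-{[tert-butyl(diphenyl)silyl]oxy}-2-methoxypropyl]-2-methoxy-4-methyl-5-(prop-2-en-1-yl)cyclopent-2-en-1-one | C=CC[C@]1(C[C@@H](OC)CO[Si](c2ccccc2)(c2ccccc2)C(C)(C)C)[C@@H](C)C=C(OC)C1=O | intermediate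
14 | (3,4,5-trimethoxyphenyl)magnesium bromide (THF solution) | COc1cc([Mg]Br)cc(OC)c1OC | starting material
15 | trimethylsilyl enol ether of the conjugate adduct of 13 (1-trimethylsilyloxy-2-methoxycyclopentene; aryl trans to methyl; silyl ether retained) | C=CC[C@]1(C[C@@H](OC)CO[Si](c2ccccc2)(c2ccccc2)C(C)(C)C)[C@@H](C)[C@H](c2cc(OC)c(OC)c(OC)c2)C(OC)=C1O[Si](C)(C)C | intermediate
16 | (2S,3S,4R)-2-[(2R)-3-hydroxy-2-methoxypropyl]-5-methoxy-3-methyl-2-(prop-2-en-1-yl)-4-(3,4,5-trimethoxyphenyl)cyclopentan-1-one (C5 epimers) | C=CC[C@]1(C[C@@H](OC)CO)[C@@H](C)[C@H](c2cc(OC)c(OC)c(OC)c2)C(OC)C1=O | intermediate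
17 | (2R)-2-methoxy-3-[(1S,4R,5S)-3-methoxy-5-methyl-2-oxo-1-(prop-2-en-1-yl)-4-(3,4,5-trimethoxyphenyl)cyclopentyl]propanal (C3 epimers of the ring) | C=CC[C@]1(C[C@@H](OC)C=O)[C@@H](C)[C@H](c2cc(OC)c(OC)c(OC)c2)C(OC)C1=O | intermediate
18 | (1R,2R,3R,5S,6S,7R)-2-hydroxy-1,3-dimethoxy-6-methyl-5-(prop-2-en-1-yl)-7-(3,4,5-trimethoxyphenyl)bicyclo[3.2.1]octan-8-one | C=CC[C@@]12C[C@@H](OC)[C@@H](O)[C@@](OC)(C1=O)[C@@H](c1cc(OC)c(OC)c(OC)c1)[C@@H]2C | target

**Totals**
Total steps: 8. Longest linear sequence: 8 steps (from 1).

**Steps most likely to fail**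

For step 3 (Proposed new method): the organolithium may add in conjugate fashion to the ethylidene lactone. Cyclization may also be promoted by lithium salts or traces of achiral acid before the chiral acid is in control, or the catalyst may be inhibited by the free hydroxyl group and residual THF; each erodes torquoselectivity at C4. Fallback with known chemistry, setting out from 6: 1-methoxyvinyllithium is added as before, but the mixture is quenched with aqueous NH4Cl and the lactol/hydroxy ketone pair (8 and 9) is isolated. O-Methylation of the open hydroxy ketone (MeOTf, 2,6-di-tert-butyl-4-methylpyridine) gives the non-hydroxylic 2-methoxy dienone F1. This is an isolated substrate of the class for which the chiral N-triflylphosphoramide catalysed Nazarov cyclization in CHCl3 is established, and the cyclization delivers 11, where the route is rejoined.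

For step 8: facial control at the aldehyde may be lost (C2 epimers) if the magnesium aldolate is not chelated, and retro-aldol equilibrium may leave the conversion incomplete.

For step 5: the hindered tetrasubstituted enolate may undergo O-allylation or only slow C-alkylation, γ-deprotonation may compete, and facial discrimination at the new quaternary centre may be insufficient. Fallback, setting out from 11: the same lithium enolate is O-acylated with allyl chloroformate to the allyl dienol carbonate F2. Pd(PPh3)4 (zerovalent palladium) in THF then triggers decarboxylative allylation (Tsuji allylation) through a π-allylpalladium enolate ion pair, which should place the allyl group on carbon, anti to the C4 methyl group, and returns to 13.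

**Further compounds**
F1 | step 3 | (4E)-4-[(2R)-3-{[tert-butyl(diphenyl)silyl]oxy}-2-methoxypropyl]-2-methoxyhexa-1,4-dien-3-one | C/C=C(/C(=O)C(=C)OC)C[C@@H](OC)CO[Si](c1ccccc1)(c1ccccc1)C(C)(C)C
F2 | step 5 | prop-2-en-1-yl (3S)-2-[(2R)-3-{[tert-butyl(diphenyl)silyl]oxy}-2-methoxypropyl]-5-methoxy-3-methylcyclopenta-1,4-dien-1-yl carbonate | C=CCOC(=O)OC1=C(C[C@@H](OC)CO[Si](c2ccccc2)(c2ccccc2)C(C)(C)C)[C@@H](C)C=C1OC
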